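**Plan**

1. Numbering: C1 (ester carbinol, i-Pr), C2–C3 (CH2), C4 (quaternary, CH3), C5 (CH2), C6–C7 (epoxide, CH3 on C7), C8 (CH2), C9 (carbinol), C10 (ring-fusion CH); ring A = C1–C2–C3–C4–C10, ring B = C4 to C10; β is the face of the C4 methyl.
2. Retrosynthesis: cut the C1–O ester bond, take the epoxide back to a C6=C7 alkene and that to a C6 ketone, and the C9 carbinol to a ketone. C6 and C9 then sit 1,4 in ring B, so C7 and C8 are both carbonyl α-carbons and the C7–C8 bond is cut as an oxidative union of two enolates, leaving a ring A 1,5-diketone.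
3. Ring A is cut at C4–CH3 (conjugate addition), C10–C9 (aldol) and C1–i-Pr (carbonyl addition), back to an achiral 3-substituted cyclopentenone.
4. Forward order: ring A, then ring B by the enolate coupling, then C9 reduction, C6=C7 alkene, ester, epoxide.
5. Stereochemistry: C4 from a chiral copper catalyst; C10 and C1 relayed from C4 (aldol anti to the larger C4 arm, i-Pr anti to the C10 chain); C9 by reduction directed from C1–OH; epoxide by epoxidation directed from C9–OH; the C7 centre formed in the coupling is erased.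
6. The diketone enters the coupling through its bis(trimethylsilyl enol ether), so the bis-enolate forms without base and never beside a free ketone (the 1,5-diketone would otherwise close by aldol).

Key step: step 10

Remark: centres or enol ether geometries that are destroyed later (C9 in 12 and 13, the ozonide carbon of 16, the enol ether geometry of 18 and 19, C7 in 20–24) are expected as mixtures; one form is drawn or the centre is left open in the SMILES.

Step 1
Reactants: 1 2-ethylacrolein
Product: 2 2-methylidenebutan-1-ol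
Conditions: NaBH4, CeCl3·7H2O, MeOH, 0 °C
Reagents that add atoms: none
Why: Luche 1,2-reduction of the enal should give the allylic alcohol without conjugate reduction; no stereocentre is formed.

Step 2
Reactants: 2 2-methylidenebutan-1-ol
Product: 3 2-(bromomethyl)but-1-ene
Conditions: PBr3, pyridine (cat.), Et2O, 0 °C
Reagents that add atoms: phosphorus tribromide BrP(Br)Br
Why: Bromination of a primary allylic alcohol with PBr3 is standard, and SN2 and SN2′ pathways give the same bromide here.

Step 3
Reactants: 3 2-(bromomethyl)but-1-ene; 4 3-ethoxycyclopent-2-en-1-one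
Product: 7 3-(2-methylidenebutyl)cyclopent-2-en-1-one, via Grignard reagent 5 (not isolated), via magnesium alkoxide adduct 6 (not isolated)
Conditions: Mg, Et2O, 0 °C; then 4, THF, −78 → 0 °C; then 1 M HCl, 0 °C
Reagents that add atoms: water O
Why: Stork–Danheiser sequence: 1,2-addition of the allylic Grignard reagent to the vinylogous ester and acid hydrolysis with carbonyl transposition should give the 3-substituted enone, brief cold acid being meant to keep the exocyclic alkene out of conjugation.

Step 4
Reactants: 7 3-(2-methylidenebutyl)cyclopent-2-en-1-one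
Product: 9 triethyl{[(3R)-3-methyl-3-(2-methylidenebutyl)cyclopent-1-en-1-yl]oxy}silane, via dimethylaluminium enolate 8 (not isolated)
Conditions: Me3Al, Cu(OTf)2 (5 mol%), chiral sulfonate-bearing imidazolinium salt (NHC precursor, 5 mol%), THF, −78 °C; then Et3SiOTf, −78 → 0 °C
Reagents that add atoms: trimethylaluminium C[Al](C)C; triethylsilyl trifluoromethanesulfonate CC[Si](CC)(CC)OS(=O)(=O)C(F)(F)F
Why: Copper-catalysed asymmetric conjugate addition of Me3Al under an N-heterocyclic carbene ligand is established for β-substituted cyclopentenones and should create the C4 quaternary centre, the ligand enantiomer being chosen for the (R) configuration, while the silyl triflate traps the aluminium enolate so that the C1–C10 enolate regiochemistry is kept.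

Step 5
Reactants: 9 silyl enol ether; 10 acetaldehyde
Product: 12 (2S,3R)-2-(1-hydroxyethyl)-3-methyl-3-(2-methylidenebutyl)cyclopentan-1-one (both carbinol epimers), via lithium enolate 11 (not isolated)
Conditions: MeLi, THF, 0 °C → rt; then 10, −78 °C; AcOH quench at −78 °C
Reagents that add atoms: none
Why: Methyllithium cleavage of the silyl enol ether gives the C10 lithium enolate regiospecifically, and its aldol addition to acetaldehyde should occur on the face anti to the larger 2-methylidenebutyl arm of C4, placing the new side chain cis to the C4 methyl (C10–H α); the carbinol configuration does not matter because C9 is oxidised in step 7.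

Step 6
Reactants: 12 aldol adduct
Product: 13 (1R,2S,3R)-2-(1-hydroxyethyl)-3-methyl-3-(2-methylidenebutyl)-1-(propan-2-yl)cyclopentan-1-ol
Conditions: i-PrMgCl, CeCl3, THF, −78 → −40 °C
Reagents that add atoms: isopropylmagnesium chloride CC(C)[Mg]Cl
Why: Organocerium 1,2-addition suppresses enolisation and β-hydride reduction of the hindered ketone, and the isopropyl group should enter the C1 carbonyl from the α face, anti to the adjacent C10 side chain, so that C1–OH ends β, cis to that chain.

Step 7
Reactants: 13 diol
Product: 14 1-[(1R,2R,5R)-2-hydroxy-5-methyl-5-(2-methylidenebutyl)-2-(propan-2-yl)cyclopentyl]ethan-1-one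
Conditions: Dess–Martin periodinane, NaHCO3, CH2Cl2, 0 °C → rt
Reagents that add atoms: none
Why: Dess–Martin oxidation converts the secondary carbinol into the C9 methyl ketone under neutral conditions, merges the carbinol epimers and cannot touch the tertiary alcohol.

Step 8
Reactants: 14 hydroxy ketone
Product: 15 1-[(1R,2R,5R)-5-methyl-5-(2-methylidenebutyl)-2-(propan-2-yl)-2-(triethylsilyloxy)cyclopentyl]ethan-1-one
Conditions: Et3SiOTf, 2,6-lutidine, CH2Cl2, −78 °C → rt
Reagents that add atoms: triethylsilyl trifluoromethanesulfonate CC[Si](CC)(CC)OS(=O)(=O)C(F)(F)F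
Why: Silyl triflate silylation is the standard way to cap a hindered tertiary alcohol, and the triethylsilyl ether blocks retro-aldol cleavage of the β-hydroxy ketone in the enolate chemistry that follows.

Step 9
Reactants: 15 silyl ether
Product: 17 1-[(1R,2R,5R)-5-methyl-5-(2-oxobutyl)-2-(propan-2-yl)-2-(triethylsilyloxy)cyclopentyl]ethan-1-one, via ozonide 16 (not isolated)
Conditions: O3, CH2Cl2, −78 °C; then PPh3, −78 °C → rt
Reagents that add atoms: ozone [O-][O+]=O
Why: Ozonolysis with reductive work-up cleaves the 1,1-disubstituted alkene to the C6 ethyl ketone and formaldehyde, the methyl ketone and the tertiary silyl ether being inert to ozone.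

Step 10
Reactants: 17 ring A 1,5-diketone
Product: 20 1α-isopropyl-4β,7β-dimethyl-1β-(triethylsilyloxy)-10αH-bicyclo[5.3.0]decane-6,9-dione (target numbering; C7 epimer drawn), via bis(trimethylsilyl enol ether) 18 (not isolated), via dilithium bis-enolate 19 (not isolated)
Conditions: Me3SiOTf, Et3N, Et2O, 0 °C → rt, Et3NH·OTf layer removed by cannula; then MeLi, 0 °C → rt; then slow addition to Fe(acac)3 (2.5 equiv), THF, 0.005 M, −78 °C → rt
Reagents that add atoms: none
Why: Soft enolisation with silyl triflate and amine converts both ketones into trimethylsilyl enol ethers (at C8 because C10 is flanked by two quaternary carbons, at C7 because C5 is neopentyl) without a free enolate ever facing a free ketone, which avoids the six-membered aldol of the 1,5-diketone, and methyllithium then releases the regiodefined dilithium bis-enolate 19 by Si–O cleavage. One-electron oxidation of one enolate by trivalent iron gives an α-keto radical that adds to the carbon terminus of the second enolate, and a second one-electron oxidation of the resulting ketyl delivers the 1,4-diketone with the new C7–C8 bond. The closest known reaction type is the iron- or copper-mediated intramolecular oxidative coupling of ketone bis-enolates to cyclic 1,4-diketones, established mainly for smaller rings. Ring B closes in a 7-endo-trig mode between chains that are trans on the adjacent ring A carbons C10 and C4, so the bicycle is trans-fused. The only new stereocentre, C7, is not reliably controlled and is erased in step 14. The step needs ring closure to outrun intermolecular coupling and hydrogen abstraction, which high dilution and slow addition of 19 to excess Fe(acac)3 are meant to secure, while C10 cannot epimerise because no base is used.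

Step 11
Reactants: 20 bicyclic dione
Product: 21 1β-hydroxy-1α-isopropyl-4β,7β-dimethyl-10αH-bicyclo[5.3.0]decane-6,9-dione
Conditions: HF·pyridine, pyridine, THF, 0 °C → rt
Reagents that add atoms: none
Why: Fluoride-mediated desilylation under buffered, non-basic conditions should free the tertiary C1–OH without retro-aldol cleavage or dehydration of the resulting β-hydroxy ketone.

Step 12
Reactants: 21 hydroxy dione
Product: 22 1β,9α-dihydroxy-1α-isopropyl-4β,7β-dimethyl-10αH-bicyclo[5.3.0]decan-6-one
Conditions: Me4NBH(OAc)3, MeCN/AcOH, −30 °C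
Reagents that add atoms: none
Why: Evans–Saksena reduction: C1–OH exchanges onto boron and delivers hydride intramolecularly to the β face of the C9 carbonyl, which should give the 1,3-anti diol with C9–OH α, while the C6 ketone has no hydroxyl within reach and is not reduced by the triacetoxyborohydride.

Step 13
Reactants: 22 diol ketone
Product: 24 9α-(tert-butyldimethylsilyloxy)-1α-isopropyl-4β,7β-dimethyl-1β-(trimethylsilyloxy)-10αH-bicyclo[5.3.0]decan-6-one, via C9 tert-butyldimethylsilyl ether 23 (not isolated)
Conditions: t-BuMe2SiOTf, 2,6-lutidine, CH2Cl2, −78 °C; then N-(trimethylsilyl)imidazole, −78 °C → rt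
Reagents that add atoms: tert-butyldimethylsilyl trifluoromethanesulfonate CC(C)(C)[Si](C)(C)OS(=O)(=O)C(F)(F)F; N-(trimethylsilyl)imidazole C[Si](C)(C)n1ccnc1
Why: Silyl triflate at low temperature silylates the secondary C9–OH in preference to the hindered tertiary C1–OH, and the N-silylimidazole then caps C1–OH as a labile trimethylsilyl ether that shields it from triflic anhydride in step 14 without enolising the C6 ketone.

Step 14
Reactants: 24 bis-silyl ether
Product: 25 9α-(tert-butyldimethylsilyloxy)-1α-isopropyl-4β,7-dimethyl-1β-(trimethylsilyloxy)-10αH-bicyclo[5.3.0]dec-6-en-6-yl trifluoromethanesulfonate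
Conditions: Tf2O, 2,6-di-tert-butyl-4-methylpyridine, CH2Cl2, 0 °C → rt
Reagents that add atoms: trifluoromethanesulfonic anhydride O=S(=O)(OS(=O)(=O)C(F)(F)F)C(F)(F)F
Why: Enol triflate formation with triflic anhydride and a hindered pyridine base favours the more substituted enol triflate and should give the C6=C7 isomer, the alternative C5 being a neopentyl methylene; the C7 stereocentre from step 10 disappears here.

Step 15
Reactants: 25 enol triflate
Product: 27 9α-(tert-butyldimethylsilyloxy)-1α-isopropyl-4β,7-dimethyl-10αH-bicyclo[5.3.0]dec-6-en-1β-ol, via trimethylsilyl ether alkene 26 (not isolated)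
Conditions: Pd(OAc)2 (5 mol%), PPh3, n-Bu3N, HCO2H, DMF, 60 °C; then K2CO3, MeOH, rt
Reagents that add atoms: none
Why: Palladium-catalysed formate reduction of the enol triflate (oxidative addition to zerovalent palladium, formate exchange, decarboxylation, reductive elimination) should give the C6=C7 trisubstituted alkene without migration, and methanolysis then removes only the trimethylsilyl group.

Step 16
Reactants: 28 vanillic acid
Product: 30 4-(benzyloxy)-3-methoxybenzoic acid, via benzyl ester 29 (not isolated)
Conditions: BnBr, K2CO3, DMF, 60 °C; then NaOH, MeOH/H2O, reflux; HCl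
Reagents that add atoms: benzyl bromide BrCc1ccccc1; sodium hydroxide [Na+].[OH-]
Why: Williamson benzylation of phenol and carboxylate followed by saponification of the benzyl ester is routine and leaves the phenol masked as a benzyl ether.

Step 17
Reactants: 30 4-(benzyloxy)-3-methoxybenzoic acid
Product: 31 4-(benzyloxy)-3-methoxybenzoyl chloride
Conditions: (COCl)2, DMF (cat.), CH2Cl2, 0 °C → rt
Reagents that add atoms: oxalyl chloride O=C(Cl)C(Cl)=O
Why: Acid chloride formation through the Vilsmeier-type chloroiminium catalyst is standard for benzoic acids.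

Step 18
Reactants: 27 alkene alcohol; 31 acid chloride
Product: 33 9α-(tert-butyldimethylsilyloxy)-1α-isopropyl-4β,7-dimethyl-10αH-bicyclo[5.3.0]dec-6-en-1β-yl 4-(benzyloxy)-3-methoxybenzoate, via lithium alkoxide 32 (not isolated)
Conditions: n-BuLi, THF, −78 °C; then 31, −78 °C → rt
Reagents that add atoms: none
Why: O-Acylation of a preformed lithium alkoxide with an aroyl chloride is the usual answer to hindered tertiary alcohols, and since no enolisable carbonyl remains and C9–OH is silylated only C1–O can be acylated.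

Step 19
Reactants: 33 silyl ether ester
Product: 34 9α-hydroxy-1α-isopropyl-4β,7-dimethyl-10αH-bicyclo[5.3.0]dec-6-en-1β-yl 4-(benzyloxy)-3-methoxybenzoate
Conditions: HF·pyridine, pyridine, THF, 0 °C → rt
Reagents that add atoms: none
Why: Fluoride cleavage of the secondary silyl ether under non-basic conditions should free C9–OH without 1,3-acyl migration from C1–O.

Step 20
Reactants: 34 homoallylic alcohol
Product: 35 6α,7α-epoxy-9α-hydroxy-1α-isopropyl-4β,7β-dimethyl-10αH-bicyclo[5.3.0]decan-1β-yl 4-(benzyloxy)-3-methoxybenzoate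
Conditions: VO(acac)2 (5 mol%), t-BuOOH, CH2Cl2, 0 °C → rt
Reagents that add atoms: tert-butyl hydroperoxide CC(C)(C)OO
Why: Vanadium-catalysed hydroxyl-directed epoxidation: the homoallylic C9–OH binds the vanadium peroxide and should deliver oxygen to the α face of the C6=C7 alkene, which is also the face free of the C4 methyl, setting C6 and C7.

Step 21
Reactants: 35 benzyl-protected epoxide
Product: 36 6α,7α-epoxy-9α-hydroxy-1α-isopropyl-4β,7β-dimethyl-10αH-bicyclo[5.3.0]decan-1β-yl 4-hydroxy-3-methoxybenzoate (CNP0315707.1)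
Conditions: H2 (1 atm), Pd/C, EtOAc, rt
Reagents that add atoms: none
Why: Hydrogenolysis of the benzyl aryl ether under neutral conditions should release the phenol, the epoxide (neither benzylic nor allylic) and the tertiary ester being expected to survive.

**Compound list**

1 | 2-ethylacrolein (2-methylidenebutanal) | C=C(CC)C=O | starting material
2 | 2-methylidenebutan-1-ol | C=C(CC)CO | intermediate
3 | 2-(bromomethyl)but-1-ene | C=C(CC)CBr | intermediate
4 | 3-ethoxycyclopent-2-en-1-one | CCOC1=CC(=O)CC1 | starting material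
5 | (2-methylidenebutyl)magnesium bromide | C=C(CC)C[Mg]Br | intermediate
6 | bromomagnesium 3-ethoxy-1-(2-methylidenebutyl)cyclopent-2-en-1-olate | CCOC1=CC(CC(=C)CC)(O[Mg]Br)CC1 | intermediate
7 | 3-(2-methylidenebutyl)cyclopent-2-en-1-one | O=C1C=C(CC(=C)CC)CC1 | intermediate
8 | dimethylaluminium (3R)-3-methyl-3-(2-methylidenebutyl)cyclopent-1-en-1-olate | C[Al](C)OC1=C[C@@](C)(CC(=C)CC)CC1 | intermediate
9 | triethyl{[(3R)-3-methyl-3-(2-methylidenebutyl)cyclopent-1-en-1-yl]oxy}silane | CC[Si](CC)(CC)OC1=C[C@@](C)(CC(=C)CC)CC1 | intermediate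
10 | acetaldehyde | CC=O | starting material
11 | lithium (3R)-3-methyl-3-(2-methylidenebutyl)cyclopent-1-en-1-olate | [Li]OC1=C[C@@](C)(CC(=C)CC)CC1 | intermediate
12 | (2S,3R)-2-(1-hydroxyethyl)-3-methyl-3-(2-methylidenebutyl)cyclopentan-1-one, hydroxyethyl cis to the ring methyl, carbinol epimers | O=C1CC[C@](C)(CC(=C)CC)[C@H]1C(C)O | intermediate
13 | (1R,2S,3R)-2-(1-hydroxyethyl)-3-methyl-3-(2-methylidenebutyl)-1-(propan-2-yl)cyclopentan-1-ol, carbinol epimers | O[C@@]1(C(C)C)CC[C@](C)(CC(=C)CC)[C@H]1C(C)O | intermediate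
14 | 1-[(1R,2R,5R)-2-hydroxy-5-methyl-5-(2-methylidenebutyl)-2-(propan-2-yl)cyclopentyl]ethan-1-one | O[C@@]1(C(C)C)CC[C@](C)(CC(=C)CC)[C@H]1C(C)=O | intermediate
15 | 1-[(1R,2R,5R)-5-methyl-5-(2-methylidenebutyl)-2-(propan-2-yl)-2-(triethylsilyloxy)cyclopentyl]ethan-1-one | CC[Si](CC)(CC)O[C@@]1(C(C)C)CC[C@](C)(CC(=C)CC)[C@H]1C(C)=O | intermediate
16 | ozonide of 15: 1-{(1R,2R,5R)-5-[(3-ethyl-1,2,4-trioxolan-3-yl)methyl]-5-methyl-2-(propan-2-yl)-2-(triethylsilyloxy)cyclopentyl}ethan-1-one | CC[Si](CC)(CC)O[C@@]1(C(C)C)CC[C@](C)(CC2(CC)OCOO2)[C@H]1C(C)=O | intermediate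
17 | 1-[(1R,2R,5R)-5-methyl-5-(2-oxobutyl)-2-(propan-2-yl)-2-(triethylsilyloxy)cyclopentyl]ethan-1-one (ring A diketone; acetyl, C4 methyl and OSiEt3 on the β face) | CC[Si](CC)(CC)O[C@@]1(C(C)C)CC[C@](C)(CC(=O)CC)[C@H]1C(C)=O | intermediate
18 | bis(trimethylsilyl enol ether) of 17 (C8=C9 and Z-C6=C7) | CC[Si](CC)(CC)O[C@@]1(C(C)C)CC[C@](C)(C/C(O[Si](C)(C)C)=C/C)[C@H]1C(=C)O[Si](C)(C)C | intermediate
19 | dilithium bis-enolate of 17 (C8=C9 and C6=C7) | CC[Si](CC)(CC)O[C@@]1(C(C)C)CC[C@](C)(C/C(O[Li])=C/C)[C@H]1C(=C)O[Li] | intermediate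
20 | 1α-isopropyl-4β,7β-dimethyl-1β-(triethylsilyloxy)-10αH-bicyclo[5.3.0]decane-6,9-dione (target numbering) | CC[Si](CC)(CC)O[C@@]1(C(C)C)CC[C@]2(C)CC(=O)[C@@H](C)CC(=O)[C@H]21 | intermediate
21 | 1β-hydroxy-1α-isopropyl-4β,7β-dimethyl-10αH-bicyclo[5.3.0]decane-6,9-dione | O[C@@]1(C(C)C)CC[C@]2(C)CC(=O)[C@@H](C)CC(=O)[C@H]21 | intermediate
22 | 1β,9α-dihydroxy-1α-isopropyl-4β,7β-dimethyl-10αH-bicyclo[5.3.0]decan-6-one | O[C@@]1(C(C)C)CC[C@]2(C)CC(=O)[C@@H](C)C[C@H](O)[C@H]21 | intermediate
23 | 9α-(tert-butyldimethylsilyloxy)-1β-hydroxy-1α-isopropyl-4β,7β-dimethyl-10αH-bicyclo[5.3.0]decan-6-one | O[C@@]1(C(C)C)CC[C@]2(C)CC(=O)[C@@H](C)C[C@H](O[Si](C)(C)C(C)(C)C)[C@H]21 | intermediate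
24 | 9α-(tert-butyldimethylsilyloxy)-1α-isopropyl-4β,7β-dimethyl-1β-(trimethylsilyloxy)-10αH-bicyclo[5.3.0]decan-6-one | C[Si](C)(C)O[C@@]1(C(C)C)CC[C@]2(C)CC(=O)[C@@H](C)C[C@H](O[Si](C)(C)C(C)(C)C)[C@H]21 | intermediate
25 | 9α-(tert-butyldimethylsilyloxy)-1α-isopropyl-4β,7-dimethyl-1β-(trimethylsilyloxy)-10αH-bicyclo[5.3.0]dec-6-en-6-yl trifluoromethanesulfonate | C[Si](C)(C)O[C@@]1(C(C)C)CC[C@]2(C)CC(OS(=O)(=O)C(F)(F)F)=C(C)C[C@H](O[Si](C)(C)C(C)(C)C)[C@H]21 | intermediate
26 | 9α-(tert-butyldimethylsilyloxy)-1α-isopropyl-4β,7-dimethyl-1β-(trimethylsilyloxy)-10αH-bicyclo[5.3.0]dec-6-ene | C[Si](C)(C)O[C@@]1(C(C)C)CC[C@]2(C)CC=C(C)C[C@H](O[Si](C)(C)C(C)(C)C)[C@H]21 | intermediate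
27 | 9α-(tert-butyldimethylsilyloxy)-1α-isopropyl-4β,7-dimethyl-10αH-bicyclo[5.3.0]dec-6-en-1β-ol | O[C@@]1(C(C)C)CC[C@]2(C)CC=C(C)C[C@H](O[Si](C)(C)C(C)(C)C)[C@H]21 | intermediate
28 | vanillic acid | COc1cc(C(=O)O)ccc1O | starting material
29 | benzyl 4-(benzyloxy)-3-methoxybenzoate | COc1cc(C(=O)OCc2ccccc2)ccc1OCc1ccccc1 | intermediate
30 | 4-(benzyloxy)-3-methoxybenzoic acid | COc1cc(C(=O)O)ccc1OCc1ccccc1 | intermediate
31 | 4-(benzyloxy)-3-methoxybenzoyl chloride | COc1cc(C(Cl)=O)ccc1OCc1ccccc1 | intermediate
32 | lithium alkoxide of 27 | [Li]O[C@@]1(C(C)C)CC[C@]2(C)CC=C(C)C[C@H](O[Si](C)(C)C(C)(C)C)[C@H]21 | intermediate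
33 | 9α-(tert-butyldimethylsilyloxy)-1α-isopropyl-4β,7-dimethyl-10αH-bicyclo[5.3.0]dec-6-en-1β-yl 4-(benzyloxy)-3-methoxybenzoate | COc1cc(C(=O)O[C@@]2(C(C)C)CC[C@]3(C)CC=C(C)C[C@H](O[Si](C)(C)C(C)(C)C)[C@H]32)ccc1OCc1ccccc1 | intermediate
34 | 9α-hydroxy-1α-isopropyl-4β,7-dimethyl-10αH-bicyclo[5.3.0]dec-6-en-1β-yl 4-(benzyloxy)-3-methoxybenzoate | COc1cc(C(=O)O[C@@]2(C(C)C)CC[C@]3(C)CC=C(C)C[C@H](O)[C@H]32)ccc1OCc1ccccc1 | intermediate
35 | 6α,7α-epoxy-9α-hydroxy-1α-isopropyl-4β,7β-dimethyl-10αH-bicyclo[5.3.0]decan-1β-yl 4-(benzyloxy)-3-methoxybenzoate | COc1cc(C(=O)O[C@@]2(C(C)C)CC[C@]3(C)C[C@@H]4O[C@]4(C)C[C@H](O)[C@H]32)ccc1OCc1ccccc1 | intermediate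
36 | CNP0315707.1: 6α,7α-epoxy-9α-hydroxy-1α-isopropyl-4β,7β-dimethyl-10αH-bicyclo[5.3.0]decan-1β-yl 4-hydroxy-3-methoxybenzoate | COc1cc(C(=O)O[C@@]2(C(C)C)CC[C@]3(C)C[C@@H]4O[C@]4(C)C[C@H](O)[C@H]32)ccc1O | target

**Step count and risks**

Total steps: 21. Longest linear sequence: 19 (steps 1–15 and 18–21); steps 16–17 prepare the acid chloride.

Step 10. The radical–enolate combination has to close a seven-membered ring and may be outrun by intermolecular coupling or by hydrogen abstraction, which returns the diketone. The fallback sets out from 17 and comes back at 20, making the same C7–C8 bond in a polar way. The bis(silyl enol ether) 18 is formed as in step 10 and treated with one equivalent of NBS (THF, −78 °C), which should brominate the more electron-rich trisubstituted C6=C7 enol ether and leave the terminal one, giving the C7-bromo ketone silyl enol ether F1. An anhydrous fluoride source (tetrabutylammonium difluorotriphenylsilicate, THF, high dilution) then frees the C8 enolate, which displaces bromide at C7 (7-exo-tet enolate alkylation) to give 20.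

Step 5. Facial selectivity at C10 may be poor, because the two C4 substituents differ only from the second atom outward; the wrong C10 epimer would carry its error into C1 in step 6. The fallback sets out from 12 and comes back at 13, replacing kinetic face selection by thermodynamic control. The aldol mixture is silylated (t-BuMe2SiOTf, 2,6-lutidine) to the silyloxy ketone F2, which is equilibrated at C10 with DBU (toluene, rt) towards the isomer with the bulky side chain trans to the larger C4 arm. Addition of i-PrMgCl/CeCl3 then gives the mono-silylated diol F3, and HF·pyridine returns 13.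

Step 18. Acylation of the crowded tertiary alkoxide (isopropyl on one side, ring fusion and C9–OSi on the other) may stall, with proton return on work-up or elimination on forcing. The fallback sets out from 27 and comes back at 33, forming the ester C–O bond at palladium. The sodium alkoxide of 27 (NaH, toluene) is carbonylated with 1-(benzyloxy)-4-iodo-2-methoxybenzene under CO (1 atm) with Pd(OAc)2 and Xantphos at 80 °C, so that an aroyl–palladium intermediate is captured by the alkoxide; no new intermediate is isolated.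

**Further compounds**

F1 | step 10 | 1-[(1S,2R,5R)-5-(3-bromo-2-oxobutyl)-5-methyl-2-(propan-2-yl)-2-(triethylsilyloxy)cyclopentyl]ethen-1-yl trimethylsilyl ether (C7-bromo ketone silyl enol ether) | CC[Si](CC)(CC)O[C@@]1(C(C)C)CC[C@](C)(CC(=O)C(C)Br)[C@H]1C(=C)O[Si](C)(C)C
F2 | step 5 | (2S,3R)-2-[1-(tert-butyldimethylsilyloxy)ethyl]-3-methyl-3-(2-methylidenebutyl)cyclopentan-1-one | O=C1CC[C@](C)(CC(=C)CC)[C@H]1C(C)O[Si](C)(C)C(C)(C)C
F3 | step 5 | (1R,2S,3R)-2-[1-(tert-butyldimethylsilyloxy)ethyl]-3-methyl-3-(2-methylidenebutyl)-1-(propan-2-yl)cyclopentan-1-ol | O[C@@]1(C(C)C)CC[C@](C)(CC(=C)CC)[C@H]1C(C)O[Si](C)(C)C(C)(C)C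
F0 | step 18 | none | none
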